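**Retrosynthetic overview**
1. The four bromines ortho and para to the two phenolic OH groups go in last, by electrophilic bromination of 5-bromo-2-(2-hydroxyphenoxy)phenol. The fifth bromine (para to the ether oxygen on ring B) is bought in place.
2. The ring B hydroxyl is carried as a methyl ether (4-bromoguaiacol). The ring A phenol is traced back to a cyclohexanone by dehydrogenative aromatisation.
3. Key disconnection: the diaryl ether C–O bond, the only strategic bond since there is no C–C bond outside the two benzene rings. It is cut between the ring B phenoxide oxygen and the α-carbon of 2-chlorocyclohexanone. That α-carbon is an enolonium (a2) equivalent of a phenol ortho carbon, so two natively nucleophilic centres are joined with reversed polarity.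
4. Ring order: ring B is bought aromatic. Ring A is bought as a saturated six-membered ketone, attached in step 1 and aromatised in step 2. No ring is made by cyclisation.

Assumption: the target has no stereocentre or stereoaxis (it is achiral), so the "single enantiomer" is the compound itself and no stereocontrol is needed.

**Route**

Step 1
Reactants: 1 4-bromo-2-methoxyphenol; 2 2-chlorocyclohexan-1-one (racemic)
Product: 3 2-(4-bromo-2-methoxyphenoxy)cyclohexan-1-one (racemic)
Conditions: K2CO3 (2 equiv), acetone, reflux, 24 h
Reagents that add atoms: none
Why: Williamson-type SN2 O-alkylation of the phenoxide by an α-haloketone, the classical enolonium (a2) equivalent, so the ketone α-carbon (natively nucleophilic, like the phenol ortho carbon it will become) acts as the electrophile; the one new stereocentre forms racemic and is erased in step 2.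

Step 2
Reactants: 3 2-(4-bromo-2-methoxyphenoxy)cyclohexan-1-one
Product: 5 2-(4-bromo-2-methoxyphenoxy)phenol, via 6-(4-bromo-2-methoxyphenoxy)cyclohex-2-en-1-one 4 (not isolated)
Conditions: Pd(OCOCF3)2 (5 mol %), 2-(dimethylamino)pyridine (10 mol %), TsOH·H2O (20 mol %), O2 (1 atm), DMSO, 80 °C, 24 h
Reagents that add atoms: none
Why: Aerobic dehydrogenative aromatisation of a cyclohexanone catalysed by divalent palladium (two rounds of Pd-enolate formation and β-hydride elimination, O2 reoxidising zerovalent palladium), passing through the enone (most likely formed on the less substituted side first) and ending in tautomerisation to the phenol, which removes the stereocentre; the methyl ether keeps the ring B oxygen from closing onto the ketone.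

Step 3
Reactants: 5 2-(4-bromo-2-methoxyphenoxy)phenol
Product: 7 2,3,4-tribromo-6-(3,5-dibromo-2-hydroxyphenoxy)phenol, via 5-bromo-2-(2-hydroxyphenoxy)phenol 6 (not isolated)
Conditions: BBr3 (3 equiv), CH2Cl2, −78 to 23 °C; H2O, 0 °C; then Br2 (4.1 equiv), 0 to 23 °C
Reagents that add atoms: bromine (Br2), BrBr
Why: BBr3 cleavage of the aryl methyl ether followed in the same flask by electrophilic aromatic bromination, in which each free OH directs bromine to its own para and ortho positions (two on ring A, two on ring B flanking the bromine already present), the positions meta to OH staying untouched at this stoichiometry; no stereocentre is involved.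

**Compound list**
1 | 4-bromo-2-methoxyphenol (4-bromoguaiacol) | COc1cc(Br)ccc1O | starting material
2 | 2-chlorocyclohexan-1-one (racemic) | O=C1CCCCC1Cl | starting material
3 | 2-(4-bromo-2-methoxyphenoxy)cyclohexan-1-one (racemic) | COc1cc(Br)ccc1OC1CCCCC1=O | intermediate
4 | 6-(4-bromo-2-methoxyphenoxy)cyclohex-2-en-1-one (racemic, not isolated) | COc1cc(Br)ccc1OC1CCC=CC1=O | intermediate
5 | 2-(4-bromo-2-methoxyphenoxy)phenol | COc1cc(Br)ccc1Oc1ccccc1O | intermediate
6 | 5-bromo-2-(2-hydroxyphenoxy)phenol (not isolated) | Oc1ccccc1Oc1ccc(Br)cc1O | intermediate
7 | 2,3,4-tribromo-6-(3,5-dibromo-2-hydroxyphenoxy)phenol (achiral) | Oc1c(Br)cc(Br)cc1Oc1cc(Br)c(Br)c(Br)c1O | target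

**Step count and risks**
Total steps: 3 (the last is a one-flask demethylation and bromination). Longest linear sequence: 3.

Risk 1, step 2 (most likely to fail). The aerobic palladium dehydrogenation may stall at enone 4, and transient zerovalent palladium may attack the aryl bromide. Fallback: enter ring A one oxidation level higher and finish without a metal. Setting out from 1, the phenoxide (Cs2CO3, DMF, 70 °C) opens commercial 7-oxabicyclo[4.1.0]heptan-2-one (2,3-epoxycyclohexanone) at the α-carbon. This gives trans-2-(4-bromo-2-methoxyphenoxy)-3-hydroxycyclohexan-1-one F1, which loses water in the same pot to give 2-(4-bromo-2-methoxyphenoxy)cyclohex-2-en-1-one F2. A single dehydrogenation with DDQ (cat. TsOH, dioxane, 100 °C) then gives phenol 5, where the route resumes.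

Risk 2, step 3. One-flask exhaustive bromination may under-brominate the hindered site between OH and Br on ring B, or over-brominate. Fallback: put the bromines in site by site. Setting out from 5, Br2 (3 equiv, AcOH, NaOAc) gives 2,4-dibromo-6-(4,5-dibromo-2-methoxyphenoxy)phenol F3 (ring A ortho/para to OH, ring B para to OMe), which is isolated and crystallised. BBr3 then gives 2,4-dibromo-6-(4,5-dibromo-2-hydroxyphenoxy)phenol F4. A single amine-mediated ortho-bromination (NBS, cat. iPr2NH, CH2Cl2) at the only remaining activated position returns to the route at target 7.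

Risk 3, step 1. The α-chloroketone may undergo Favorskii rearrangement, dehydrohalogenation or self-condensation instead of clean substitution. Fallback: make the C–O bond at the alcohol oxidation level and oxidise afterwards. Setting out from 1, the phenoxide opens cyclohexene oxide (K2CO3, DMF, 110 °C) to give trans-2-(4-bromo-2-methoxyphenoxy)cyclohexan-1-ol F5 (racemic). Dess–Martin periodinane oxidation of the alcohol returns to the route at ketone 3.

**Further compounds**
F1 | step 2 | trans-2-(4-bromo-2-methoxyphenoxy)-3-hydroxycyclohexan-1-one (racemic, one enantiomer drawn) | COc1cc(Br)ccc1O[C@@H]1C(=O)CCC[C@H]1O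
F2 | step 2 | 2-(4-bromo-2-methoxyphenoxy)cyclohex-2-en-1-one | COc1cc(Br)ccc1OC1=CCCCC1=O
F3 | step 3 | 2,4-dibromo-6-(4,5-dibromo-2-methoxyphenoxy)phenol | COc1cc(Br)c(Br)cc1Oc1cc(Br)cc(Br)c1O
F4 | step 3 | 2,4-dibromo-6-(4,5-dibromo-2-hydroxyphenoxy)phenol | Oc1cc(Br)c(Br)cc1Oc1cc(Br)cc(Br)c1O
F5 | step 1 | trans-2-(4-bromo-2-methoxyphenoxy)cyclohexan-1-ol (racemic, one enantiomer drawn) | COc1cc(Br)ccc1O[C@@H]1CCCC[C@H]1O
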